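## The problem

The target is (2S)-5-hydroxy-7-methoxyflavanone whose 4'-oxygen is also the C3 oxygen of kaempferol. Two C15 flavonoid units are therefore joined by a single ether oxygen, and two different benzopyranone rings have to be built around that link. The oxygen is the hard atom: on the flavonol side it sits on C3 between the C2 aryl group and the C4 carbonyl, where it is a hindered, chelated and weakly nucleophilic enol oxygen that resists arylation. There is one stereocenter, C2 of the flavanone, and nothing else in the molecule can control it, so a catalyst must. C2 is benzylic, β to the ketone and bonded to a phenoxide leaving group, so base reopens ring C and racemises it; it must be set late and followed only by neutral steps. Four phenols must be freed at the end beside a 7-methoxy group that stays, which points to benzyl ethers and a final hydrogenolysis. The flavonol γ-pyrone limits the reagents: hot alkali opens it, organolithium reagents add to it, Lewis-acidic aluminium hydrides reduce it, and its carbonyl oxygen gives chloropyrylium salts with acid chlorides. The enabling feature is ring B of the flavanone: a benzene with only two substituents, para, carbon at C1' and the ether oxygen at C4', with C2', C3', C5' and C6' all CH. That is the pattern left when a 2-pyrone with a carboxyl group at C5 takes up an alkoxyalkyne across C3 and C6 and loses CO2, so the arene can be grown onto the oxygen.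

## Retrosynthesis

**22 to 21 (O–benzyl bonds).** The four phenols of target 22 are carried as benzyl ethers in flavanone 21. Hydrogenolysis is neutral, so C2 is safe. Acetals would not survive the acid used earlier, and silyl ethers would not survive the base. The forward step must stop before the benzylic C2–O bond or the ketone reacts.

**21 to 19 (O1–C2 of ring C).** Cutting C2–aryl or C4–C4a would need ring B as an organometallic reagent, which a pyrone-derived benzoate does not supply. The oxa-Michael cut uses the carbon substituent of ring B as an aldehyde. A bare 2'-hydroxychalcone closes reversibly and with modest facial control. Alkylidene β-keto ester 19 is doubly activated and offers a bifunctional catalyst two carbonyl groups to hold; the tert-butyl ester is lost through 20 as isobutene and CO2. The forward step needs high facial selectivity and no racemisation during decarboxylation.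

**19 to 15 and 18 (the C=C bond).** A Knoevenagel condensation divides 19 into aldehyde 15, which holds the flavonol and ring B, and ring A keto ester 18. It runs under buffered amine catalysis, whereas a Claisen–Schmidt condensation would expose the pyranone to concentrated alkali.

**18 to 17 to 16.** Keto ester 18 comes from acetophenone 17 by C-acylation of its enolate. Ketone 17 comes from commercial 2',6'-dihydroxy-4'-methoxyacetophenone 16 by monobenzylation. The benzyl group keeps the second phenol out of the ring closure and leaves with the others.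

**15 to 14 to 12 to 11 (oxidation level).** Aldehyde 15 is reached from ester 11 through acid 12 and alcohol 14. Direct aluminium hydride reduction of 11 is rejected because the Lewis-basic pyranone carbonyl would compete. An acid chloride is rejected because it would turn the pyranone into a chloropyrylium salt. The mixed anhydride 13 with borohydride is chosen because flavones are inert to borohydride. These three steps are the price of the pyrone delivering ring B at the carboxyl level.

**11 to 8 and 9 (C2'–C3' and C4'–C5', the key cut).** Cutting the O–C4' bond instead would require arylating flavonol 4 at its most hindered oxygen. Cutting two ring bonds leads to commercial methyl coumalate 9 and ynol ether 8, in which the oxygen is bonded to an unhindered sp carbon. The cycloadduct 10 loses CO2 and is aromatic at once. The forward step needs para regiochemistry and a cycloaddition faster than decomposition of 8.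

**8 to 5 to 4.** The triple bond comes from vinyl ether 5 by bromine addition and double dehydrobromination through 6 and 7. Vinyl ether 5 comes from flavonol 4 by transfer vinylation. The halogen–lithium exchange route to aryl ynol ethers is excluded because alkyllithium reagents add to the pyranone.

**4 to 2 to 1.** The C3 oxygen is introduced by epoxidising flavone 2 through 3, and 2 is the tribenzyl ether of commercial apigenin 1. Algar–Flynn–Oyamada oxidation of the corresponding chalcone is avoided because a 6'-alkoxy group diverts it to aurones.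

## Roads not taken

**Alternative 1:** The flavonol pyranone is cut at C4–C4a and O1–C2, leading to phloroglucinol A3 and the α-aryloxy β-keto ester A2.
- Forward step: A2 heated with A3 loses alcohol to an acylketene, which C-acylates the triphenol; cyclodehydration gives the 3-aryloxyflavone A1.
- Merits: the awkward ether is made before the chromone exists, by a simple displacement α to a keto ester. A3 raises no regiochemical question. A1 is reached in fewer operations than ester 11, and in that respect this road is better.
- Weak points: the temperature needed to form an acylketene from a plain ester stresses the benzyl ether and the keto ester. Chromone closure competes with coumarin closure and with O-acylation, and the α-substituent makes this worse. A1 has two free phenols to protect. Its aryl bromide still needs a catalytic carbonylation to become the aldehyde, since halogen–metal exchange would attack the chromone.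
- Comparison: against the shorter count, the chosen plan offers mild conditions throughout, a flavonol core taken intact from apigenin 1, and a ring B that arrives already bearing its carbon substituent.

**Alternative 2:** Ring C of the flavanone is cut at C3–C4 and O1–C2.
- Forward step: an oxocarbenium ion from 2-hydroxy-4,6-dimethoxybenzaldehyde A5 and trimethyl orthoformate A7, paired with the anion of a confined chiral Brønsted acid, adds the styrene A6 and gives the 2,4-cis flavan A4.
- Merits: this is the only plan in which the stereocenter is made in the ring-forming step under direct catalyst control. That is better than the chosen plan, which must activate the chalcone with an ester and remove it again.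
- Weak points: A6 is the 4-vinylphenyl ether of the protected flavonol, so the hindered C3 oxygen must still be arylated; the hard bond is presupposed. A4 is at the wrong oxidation level at C4 and carries a 5-methoxy group, so a benzylic oxidation and a selective demethylation follow. A styrene whose para-aryloxy group is an electron-poor chromone is a modest nucleophile, and the basic pyranone oxygen may compete for the acid.
- Comparison: the chosen plan offers the correct oxidation level and the 5-O/7-O differentiation from the outset in 18, and it solves the ether problem.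

**Alternative 3:** C3 of the flavonol is removed as a single carbon (C2–C3 and C3–C4).
- Forward step: the 2-aryl-3-silyloxybenzofuran A9 is cyclopropanated by the aryloxychlorocarbene released from the chlorodiazirine A10, and the adduct opens with loss of the silyl chloride to the ring-expanded 3-aryloxyflavone A8.
- Merits: C3 arrives with its aryloxy group attached, so, as in the chosen plan, the crowded oxygen never acts as a nucleophile towards an arene. No thermally fragile ynol ether is needed, which is an advantage over the chosen plan.
- Weak points: halodiazirines are energetic and must be handled cold. The stabilised carbene must attack a tetrasubstituted, aromatic furan double bond flanked by an aryl group and a peri benzyloxy group. The insertion is little explored for oxygen-substituted carbenes. A8, like A1, ends in an aryl bromide that still needs carbonylation.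
- Comparison: the length is similar. The chosen plan offers a bench-stable commercial pyrone 9, purely thermal pericyclic chemistry, and an ester that is already the carbon needed for ring C.

Key step: step 5

## Route

Assumption: in step 12 the quinidine-derived thiourea is taken to give the 2S series, by analogy with simpler 2-arylchromanones; I could not confirm the sense from memory, so it must be checked on the first closure, and the quinine-derived pseudoenantiomer replaces it unchanged if the sense is opposite.

Abbreviation in names: FlO = {5,7-bis(benzyloxy)-2-[4-(benzyloxy)phenyl]-4-oxo-4H-chromen-3-yl}oxy.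

Step 1
Reactants: 1 apigenin (5,7-dihydroxy-2-(4-hydroxyphenyl)-4H-chromen-4-one)
Product: 2 5,7-bis(benzyloxy)-2-[4-(benzyloxy)phenyl]-4H-chromen-4-one
Conditions: BnBr (4.5 equiv), K2CO3 (6 equiv), DMF, 70 °C
Reagents that add atoms: benzyl bromide, BrCc1ccccc1
Why: Williamson ether synthesis on all three phenoxides; the chelated 5-OH is the slowest and is driven by excess reagent and heat in a dipolar aprotic solvent.

Step 2
Reactants: 2 5,7-bis(benzyloxy)-2-[4-(benzyloxy)phenyl]-4H-chromen-4-one
Product: 4 5,7-bis(benzyloxy)-2-[4-(benzyloxy)phenyl]-3-hydroxy-4H-chromen-4-one, via flavone 2,3-epoxide 3 (not isolated)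
Conditions: dimethyldioxirane (acetone solution, 2 equiv), CH2Cl2, 0 °C to rt; then p-TsOH·H2O (cat.), CH2Cl2, rt
Reagents that add atoms: dimethyldioxirane, CC1(C)OO1
Why: Dioxirane epoxidation of the enol-ether-like C2–C3 double bond gives 3; acid opens it at the oxocarbenium-stabilised C2 and loss of the C3 proton gives the flavonol. This is the known flavone-to-flavonol oxidation and has no aurone branch.

Step 3
Reactants: 4 5,7-bis(benzyloxy)-2-[4-(benzyloxy)phenyl]-3-hydroxy-4H-chromen-4-one
Product: 5 5,7-bis(benzyloxy)-2-[4-(benzyloxy)phenyl]-3-(ethenyloxy)-4H-chromen-4-one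
Conditions: vinyl acetate (3 equiv), [Ir(cod)Cl]2 (2 mol%), Na2CO3 (0.6 equiv), toluene, 100 °C
Reagents that add atoms: vinyl acetate, CC(=O)OC=C
Why: Iridium-catalysed transfer vinylation of a phenol-type hydroxyl from vinyl acetate; the 3-OH is the only free hydroxyl, and the vinyl ether cannot undergo a Claisen rearrangement because it has no allyl unit.

Step 4
Reactants: 5 5,7-bis(benzyloxy)-2-[4-(benzyloxy)phenyl]-3-(ethenyloxy)-4H-chromen-4-one
Product: 8 5,7-bis(benzyloxy)-2-[4-(benzyloxy)phenyl]-3-(ethynyloxy)-4H-chromen-4-one, via 1,2-dibromoethyl ether 6 (not isolated), via (Z)-2-bromovinyl ether 7 (not isolated)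
Conditions: Br2 (1.0 equiv), CH2Cl2, −78 °C; then KN(SiMe3)2 (3.2 equiv), THF, −78 to −40 °C; pH 7 buffer, −78 °C; rapid filtration through basic alumina, used at once
Reagents that add atoms: none
Why: Bromine adds to the enol ether double bond at −78 °C much faster than it substitutes ring A, giving 6; loss of the labile α-bromide gives 7, and anti E2 elimination from the Z bromoalkene gives the alkyne (the classical route to aryloxyacetylenes). The hindered silylamide does not add to the pyranone, and the third equivalent holds the product as its acetylide until the cold buffered quench.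

Step 5
Reactants: 8 5,7-bis(benzyloxy)-2-[4-(benzyloxy)phenyl]-3-(ethynyloxy)-4H-chromen-4-one; 9 methyl coumalate (methyl 2-oxo-2H-pyran-5-carboxylate)
Product: 11 methyl 4-(FlO)benzoate, via bridged lactone 10 (not isolated)
Conditions: 9 (3 equiv), BHT (5 mol%), toluene, 110 °C, sealed tube, argon
Reagents that add atoms: none
Why: This is an inverse-demand (4+2) cycloaddition in which the HOMO of 8, largest at the terminal CH carbon, meets the LUMO of 9, largest at C6; the CH carbon bonds to C6 and the oxygen-bearing carbon to C3 in a concerted, asynchronous step. Ring B closes by intermolecular (4+2) cycloaddition, which gives the 2-oxabicyclo[2.2.2]octadienone 10. Lactone 10 then loses CO2 by retro-(4+2) cycloreversion at the reaction temperature and is aromatic at once; because the dienophile is an alkyne, no oxidation or elimination is needed and the flavonyloxy group cannot be expelled. The closest known reaction type is the Diels–Alder reaction with CO2 extrusion of coumalate esters with ynamines, alkynyl ethers and ketene acetals, which gives para-substituted benzoates. No stereocenter remains in the product, since the two bridgeheads of 10 become arene carbons. The step needs para over meta selectivity, which the polarity match secures: C6 is β to the ester and the terminus of the vinylogous lactone, and the ether oxygen makes the CH carbon of 8 the nucleophilic end. Sterics agree, since the bulky flavonyloxy group sits on the carbon that bonds to unsubstituted C3. The crowded flavonol oxygen forms no bond in this step, and 8 has no C–H β to oxygen on the flavonyl side, so the retro-ene route to a ketene that limits alkyl ynol ethers is closed.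

Step 6
Reactants: 11 methyl 4-(FlO)benzoate
Product: 12 4-(FlO)benzoic acid
Conditions: LiOH·H2O (3 equiv), THF/MeOH/H2O, rt; then 1 M HCl
Reagents that add atoms: lithium hydroxide, [Li+].[OH-]
Why: Saponification of an aryl methyl ester at room temperature; a 2,3-disubstituted γ-pyrone is not opened by cold dilute hydroxide and the diaryl ether is inert.

Step 7
Reactants: 12 4-(FlO)benzoic acid
Product: 14 [4-(FlO)phenyl]methanol, via mixed carbonic anhydride 13 (not isolated)
Conditions: i-BuOCOCl (1.2 equiv), N-methylmorpholine (1.3 equiv), THF, −15 °C; then NaBH4 (3 equiv), H2O, −15 to 0 °C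
Reagents that add atoms: none
Why: Mixed-anhydride activation and borohydride reduction at the aroyl carbonyl; flavones are inert to NaBH4 under these conditions, which is the reason for choosing this over aluminium hydride reduction of 11 or an acid chloride.

Step 8
Reactants: 14 [4-(FlO)phenyl]methanol
Product: 15 4-(FlO)benzaldehyde
Conditions: activated MnO2 (15 equiv), CH2Cl2, rt
Reagents that add atoms: none
Why: Heterogeneous MnO2 oxidation of a benzylic alcohol stops at the aldehyde and leaves benzyl ethers and the chromone alone.

Step 9
Reactants: 16 2',6'-dihydroxy-4'-methoxyacetophenone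
Product: 17 1-[2-(benzyloxy)-6-hydroxy-4-methoxyphenyl]ethanone
Conditions: BnBr (1.05 equiv), K2CO3 (1.2 equiv), acetone, reflux
Reagents that add atoms: benzyl bromide, BrCc1ccccc1
Why: Williamson monobenzylation; after the first alkylation the remaining hydroxyl is locked in a hydrogen bond to the acetyl group and is not alkylated by one equivalent under mild base.

Step 10
Reactants: 17 1-[2-(benzyloxy)-6-hydroxy-4-methoxyphenyl]ethanone
Product: 18 tert-butyl 3-[2-(benzyloxy)-6-hydroxy-4-methoxyphenyl]-3-oxopropanoate
Conditions: LiN(SiMe3)2 (3.2 equiv), THF, −78 °C; then Boc2O (1.1 equiv), −78 to −20 °C; aq. NH4Cl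
Reagents that add atoms: di-tert-butyl dicarbonate, CC(C)(C)OC(=O)OC(=O)OC(C)(C)C
Why: Claisen-type C-acylation of the phenoxide–enolate dianion, either directly or by O-acylation followed by Baker–Venkataraman-type O-to-C transfer. The third equivalent of base takes up the acidic β-keto ester, and the tert-butyl ester resists lactonisation to a 4-hydroxycoumarin in the cold.

Step 11
Reactants: 15 4-(FlO)benzaldehyde; 18 tert-butyl 3-[2-(benzyloxy)-6-hydroxy-4-methoxyphenyl]-3-oxopropanoate
Product: 19 tert-butyl 2-[2-(benzyloxy)-6-hydroxy-4-methoxybenzoyl]-3-[4-(FlO)phenyl]prop-2-enoate (alkene geometry not assigned)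
Conditions: piperidine (0.2 equiv), AcOH (0.2 equiv), 4 Å molecular sieves, toluene, rt
Reagents that add atoms: none
Why: Knoevenagel condensation through the piperidinium iminium ion of 15 under buffered, nearly neutral conditions, which spares the pyranone the alkali of a Claisen–Schmidt condensation.

Step 12
Reactants: 19 tert-butyl 2-[2-(benzyloxy)-6-hydroxy-4-methoxybenzoyl]-3-[4-(FlO)phenyl]prop-2-enoate
Product: 21 (2S)-5-(benzyloxy)-7-methoxy-2-[4-(FlO)phenyl]-2,3-dihydro-4H-chromen-4-one, via flavanone 3-carboxylate 20 (not isolated)
Conditions: 1-[3,5-bis(trifluoromethyl)phenyl]-3-[(9R)-6'-methoxycinchonan-9-yl]thiourea (quinidine-derived, 10 mol%), toluene, −25 °C; then p-TsOH·H2O (1 equiv), 80 °C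
Reagents that add atoms: none
Why: Organocatalytic asymmetric intramolecular oxa-Michael addition: the thiourea holds the β-keto ester by two hydrogen bonds while the quinuclidine nitrogen deprotonates the phenol and delivers it to one face of the alkene, so the catalyst sets C2. Acid then cleaves the tert-butyl ester and the β-keto acid decarboxylates without touching C2. The ester makes the closure fast, two-point bound and irreversible at −25 °C, which a bare 2'-hydroxychalcone is not.

Step 13
Reactants: 21 (2S)-5-(benzyloxy)-7-methoxy-2-[4-(FlO)phenyl]-2,3-dihydro-4H-chromen-4-one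
Product: 22 (2S)-5-hydroxy-2-[4-({5,7-dihydroxy-2-(4-hydroxyphenyl)-4-oxo-4H-chromen-3-yl}oxy)phenyl]-7-methoxy-2,3-dihydro-4H-chromen-4-one (CNP0173006.1)
Conditions: H2 (1 atm), 10% Pd/C, EtOAc/MeOH, rt
Reagents that add atoms: none
Why: Hydrogenolysis of the four benzyl ethers under neutral conditions; the tetrasubstituted pyranone double bond, the aryl ketone and the methyl ether should survive at 1 atm and room temperature, and C2 cannot epimerise without base.

## Compound list

1 | apigenin, 5,7-dihydroxy-2-(4-hydroxyphenyl)-4H-chromen-4-one | O=c1cc(-c2ccc(O)cc2)oc2cc(O)cc(O)c12 | starting material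
2 | 5,7-bis(benzyloxy)-2-[4-(benzyloxy)phenyl]-4H-chromen-4-one | O=c1cc(-c2ccc(OCc3ccccc3)cc2)oc2cc(OCc3ccccc3)cc(OCc3ccccc3)c12 | intermediate
3 | racemic 5,7-bis(benzyloxy)-2-[4-(benzyloxy)phenyl]-2,3-epoxy-2,3-dihydro-4H-chromen-4-one (not isolated) | O=C1C2OC2(c2ccc(OCc3ccccc3)cc2)Oc2cc(OCc3ccccc3)cc(OCc3ccccc3)c12 | intermediate
4 | 5,7-bis(benzyloxy)-2-[4-(benzyloxy)phenyl]-3-hydroxy-4H-chromen-4-one | O=c1c(O)c(-c2ccc(OCc3ccccc3)cc2)oc2cc(OCc3ccccc3)cc(OCc3ccccc3)c12 | intermediate
5 | 5,7-bis(benzyloxy)-2-[4-(benzyloxy)phenyl]-3-(ethenyloxy)-4H-chromen-4-one | C=COc1c(-c2ccc(OCc3ccccc3)cc2)oc2cc(OCc3ccccc3)cc(OCc3ccccc3)c2c1=O | intermediate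
6 | racemic 5,7-bis(benzyloxy)-2-[4-(benzyloxy)phenyl]-3-(1,2-dibromoethoxy)-4H-chromen-4-one (not isolated) | BrCC(Br)Oc1c(-c2ccc(OCc3ccccc3)cc2)oc2cc(OCc3ccccc3)cc(OCc3ccccc3)c2c1=O | intermediate
7 | 5,7-bis(benzyloxy)-2-[4-(benzyloxy)phenyl]-3-[(Z)-2-bromoethenyloxy]-4H-chromen-4-one (not isolated) | Br/C=C\Oc1c(-c2ccc(OCc3ccccc3)cc2)oc2cc(OCc3ccccc3)cc(OCc3ccccc3)c2c1=O | intermediate
8 | 5,7-bis(benzyloxy)-2-[4-(benzyloxy)phenyl]-3-(ethynyloxy)-4H-chromen-4-one | C#COc1c(-c2ccc(OCc3ccccc3)cc2)oc2cc(OCc3ccccc3)cc(OCc3ccccc3)c2c1=O | intermediate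
9 | methyl coumalate, methyl 2-oxo-2H-pyran-5-carboxylate | COC(=O)C1=COC(=O)C=C1 | starting material
10 | racemic methyl 8-({5,7-bis(benzyloxy)-2-[4-(benzyloxy)phenyl]-4-oxo-4H-chromen-3-yl}oxy)-3-oxo-2-oxabicyclo[2.2.2]octa-5,7-diene-6-carboxylate (not isolated) | COC(=O)C1=CC2C(=O)OC1C=C2Oc1c(-c2ccc(OCc3ccccc3)cc2)oc2cc(OCc3ccccc3)cc(OCc3ccccc3)c2c1=O | intermediate
11 | methyl 4-({5,7-bis(benzyloxy)-2-[4-(benzyloxy)phenyl]-4-oxo-4H-chromen-3-yl}oxy)benzoate | COC(=O)c1ccc(Oc2c(-c3ccc(OCc4ccccc4)cc3)oc3cc(OCc4ccccc4)cc(OCc4ccccc4)c3c2=O)cc1 | intermediate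
12 | 4-({5,7-bis(benzyloxy)-2-[4-(benzyloxy)phenyl]-4-oxo-4H-chromen-3-yl}oxy)benzoic acid | OC(=O)c1ccc(Oc2c(-c3ccc(OCc4ccccc4)cc3)oc3cc(OCc4ccccc4)cc(OCc4ccccc4)c3c2=O)cc1 | intermediate
13 | 4-(FlO)benzoic isobutyl carbonic anhydride (not isolated) | CC(C)COC(=O)OC(=O)c1ccc(Oc2c(-c3ccc(OCc4ccccc4)cc3)oc3cc(OCc4ccccc4)cc(OCc4ccccc4)c3c2=O)cc1 | intermediate
14 | 5,7-bis(benzyloxy)-2-[4-(benzyloxy)phenyl]-3-[4-(hydroxymethyl)phenoxy]-4H-chromen-4-one | OCc1ccc(Oc2c(-c3ccc(OCc4ccccc4)cc3)oc3cc(OCc4ccccc4)cc(OCc4ccccc4)c3c2=O)cc1 | intermediate
15 | 4-({5,7-bis(benzyloxy)-2-[4-(benzyloxy)phenyl]-4-oxo-4H-chromen-3-yl}oxy)benzaldehyde | O=Cc1ccc(Oc2c(-c3ccc(OCc4ccccc4)cc3)oc3cc(OCc4ccccc4)cc(OCc4ccccc4)c3c2=O)cc1 | intermediate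
16 | 2',6'-dihydroxy-4'-methoxyacetophenone | CC(=O)c1c(O)cc(OC)cc1O | starting material
17 | 1-[2-(benzyloxy)-6-hydroxy-4-methoxyphenyl]ethanone | CC(=O)c1c(O)cc(OC)cc1OCc1ccccc1 | intermediate
18 | tert-butyl 3-[2-(benzyloxy)-6-hydroxy-4-methoxyphenyl]-3-oxopropanoate | CC(C)(C)OC(=O)CC(=O)c1c(O)cc(OC)cc1OCc1ccccc1 | intermediate
19 | tert-butyl 2-[2-(benzyloxy)-6-hydroxy-4-methoxybenzoyl]-3-[4-({5,7-bis(benzyloxy)-2-[4-(benzyloxy)phenyl]-4-oxo-4H-chromen-3-yl}oxy)phenyl]prop-2-enoate, alkene geometry not assigned | CC(C)(C)OC(=O)C(=Cc1ccc(Oc2c(-c3ccc(OCc4ccccc4)cc3)oc3cc(OCc4ccccc4)cc(OCc4ccccc4)c3c2=O)cc1)C(=O)c1c(O)cc(OC)cc1OCc1ccccc1 | intermediate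
20 | tert-butyl (2S)-5-(benzyloxy)-7-methoxy-4-oxo-2-[4-(FlO)phenyl]chromane-3-carboxylate, C3 epimers and enol form (not isolated) | COc1cc(OCc2ccccc2)c2c(c1)O[C@H](c1ccc(Oc3c(-c4ccc(OCc5ccccc5)cc4)oc4cc(OCc5ccccc5)cc(OCc5ccccc5)c4c3=O)cc1)C(C(=O)OC(C)(C)C)C2=O | intermediate
21 | (2S)-5-(benzyloxy)-2-[4-({5,7-bis(benzyloxy)-2-[4-(benzyloxy)phenyl]-4-oxo-4H-chromen-3-yl}oxy)phenyl]-7-methoxy-2,3-dihydro-4H-chromen-4-one | COc1cc(OCc2ccccc2)c2c(c1)O[C@H](c1ccc(Oc3c(-c4ccc(OCc5ccccc5)cc4)oc4cc(OCc5ccccc5)cc(OCc5ccccc5)c4c3=O)cc1)CC2=O | intermediate
22 | (2S)-5-hydroxy-2-[4-({5,7-dihydroxy-2-(4-hydroxyphenyl)-4-oxo-4H-chromen-3-yl}oxy)phenyl]-7-methoxy-2,3-dihydro-4H-chromen-4-one | COc1cc(O)c2c(c1)O[C@H](c1ccc(Oc3c(-c4ccc(O)cc4)oc4cc(O)cc(O)c4c3=O)cc1)CC2=O | target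

## Step count and least certain steps

Total: 13 steps. Longest linear sequence: 11 steps (steps 1–8 and 11–13, from apigenin 1); the ring A branch is steps 9 and 10.

**Step 5 (key step).** The terminal ynol ether may oligomerise or be hydrated faster than it cycloadds, because the flavonyl oxygen is a weaker donor than the nitrogen or alkyl-oxygen substituents of the precedent. A more synchronous transition state could also erode the para selectivity. The fallback sets out from flavonol 4 and rejoins at 11. It is the known metal-free O-arylation of phenols with diaryliodonium salts, which tolerates hindered oxygens. The salt (4-methoxycarbonylphenyl)(2,4,6-trimethoxyphenyl)iodonium p-toluenesulfonate F1 is made in one operation from methyl 4-iodobenzoate, mCPBA, p-TsOH and 1,3,5-trimethoxybenzene. Treating 4 with F1 and KOt-Bu in THF at room temperature should transfer the ester-bearing aryl group by ligand coupling at iodine and give 11. This fallback bypasses the ynol ether entirely and is shorter than the route through steps 3–5.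

**Step 4.** Nuclear bromination of ring A at C6 or C8 may compete with addition to the vinyl ether, and 8 may decompose during isolation. The fallback sets out from 4 and rejoins at 8. The potassium salt of 4 is added to chloroacetylene generated in situ from cis-1,2-dichloroethene and KOt-Bu in DMSO/THF. Anti addition should give 5,7-bis(benzyloxy)-2-[4-(benzyloxy)phenyl]-3-[(Z)-2-chloroethenyloxy]-4H-chromen-4-one F2. KN(SiMe3)2 in THF at −78 °C then eliminates HCl to 8, and no electrophilic halogen meets ring A. I am less sure of the precedent for phenoxide addition to chloroacetylene than for the other fallbacks.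

**Step 12.** Facial selectivity may be poor, because the 6'-benzyloxy group twists the aroyl group out of the plane the catalyst binds. Racemic closure may already begin under the amine of step 11, acid at 80 °C may partly racemise C2 by ring opening, and the sense of induction may be the opposite one. The fallback sets out from 19 and rejoins at 21. Closure with Et3N and decarboxylation with p-TsOH should give, through the racemic tert-butyl 5-(benzyloxy)-7-methoxy-4-oxo-2-[4-(FlO)phenyl]chromane-3-carboxylate F3, the racemic 5-(benzyloxy)-7-methoxy-2-[4-(FlO)phenyl]-2,3-dihydro-4H-chromen-4-one F4. Preparative chromatography on a chiral stationary phase then separates 21 from its mirror image, the (2R)-flavanone F5. F5 can be returned to F4 with an amine base through the chalcone and resolved again.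

**Step 3.** The chelating 3-hydroxy-4-oxo unit may sequester the iridium catalyst and stall the vinyl transfer, or acetyl transfer may compete. The fallback sets out from 4 and rejoins at 5. Alkylation with excess 1,2-dibromoethane and K2CO3 in DMF should give 5,7-bis(benzyloxy)-2-[4-(benzyloxy)phenyl]-3-(2-bromoethoxy)-4H-chromen-4-one F6. E2 elimination with KOt-Bu in THF at 0 °C then gives 5.

**Step 13.** Over-reduction may occur before the last, chelation-deactivated benzyl ether is cleaved: hydrogenolysis of the benzylic C2–O bond of the flavanone or reduction of its ketone. The fallback sets out from 21 and ends at 22. Lewis-acid debenzylation with BCl3 and pentamethylbenzene as cation scavenger in CH2Cl2 at −78 °C, quenched with MeOH, is non-reductive and non-basic. The aryl methyl ether should survive at that temperature.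

## Further compounds

F1 | step 5 | (4-methoxycarbonylphenyl)(2,4,6-trimethoxyphenyl)iodonium p-toluenesulfonate | COC(=O)c1ccc([I+]c2c(OC)cc(OC)cc2OC)cc1.Cc1ccc(S(=O)(=O)[O-])cc1
F2 | step 4 | 5,7-bis(benzyloxy)-2-[4-(benzyloxy)phenyl]-3-[(Z)-2-chloroethenyloxy]-4H-chromen-4-one | Cl/C=C\Oc1c(-c2ccc(OCc3ccccc3)cc2)oc2cc(OCc3ccccc3)cc(OCc3ccccc3)c2c1=O
F3 | step 12 | racemic tert-butyl 5-(benzyloxy)-7-methoxy-4-oxo-2-[4-(FlO)phenyl]chromane-3-carboxylate | COc1cc(OCc2ccccc2)c2c(c1)OC(c1ccc(Oc3c(-c4ccc(OCc5ccccc5)cc4)oc4cc(OCc5ccccc5)cc(OCc5ccccc5)c4c3=O)cc1)C(C(=O)OC(C)(C)C)C2=O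
F4 | step 12 | racemic 5-(benzyloxy)-7-methoxy-2-[4-(FlO)phenyl]-2,3-dihydro-4H-chromen-4-one | COc1cc(OCc2ccccc2)c2c(c1)OC(c1ccc(Oc3c(-c4ccc(OCc5ccccc5)cc4)oc4cc(OCc5ccccc5)cc(OCc5ccccc5)c4c3=O)cc1)CC2=O
F5 | step 12 | (2R)-5-(benzyloxy)-7-methoxy-2-[4-(FlO)phenyl]-2,3-dihydro-4H-chromen-4-one | COc1cc(OCc2ccccc2)c2c(c1)O[C@@H](c1ccc(Oc3c(-c4ccc(OCc5ccccc5)cc4)oc4cc(OCc5ccccc5)cc(OCc5ccccc5)c4c3=O)cc1)CC2=O
F6 | step 3 | 5,7-bis(benzyloxy)-2-[4-(benzyloxy)phenyl]-3-(2-bromoethoxy)-4H-chromen-4-one | BrCCOc1c(-c2ccc(OCc3ccccc3)cc2)oc2cc(OCc3ccccc3)cc(OCc3ccccc3)c2c1=O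
F0 | step 13 | none | none
A1 | alternative 1 | 2-[4-(benzyloxy)phenyl]-3-(4-bromophenoxy)-5,7-dihydroxy-4H-chromen-4-one | Oc1cc(O)c2c(c1)oc(-c1ccc(OCc3ccccc3)cc1)c(Oc1ccc(Br)cc1)c2=O
A2 | alternative 1 | racemic ethyl 3-[4-(benzyloxy)phenyl]-2-(4-bromophenoxy)-3-oxopropanoate | CCOC(=O)C(Oc1ccc(Br)cc1)C(=O)c1ccc(OCc2ccccc2)cc1
A3 | alternative 1 | phloroglucinol | Oc1cc(O)cc(O)c1
A4 | alternative 2 | (2S,4S)-4,5,7-trimethoxy-2-[4-(FlO)phenyl]chromane | COc1cc(OC)c2c(c1)O[C@H](c1ccc(Oc3c(-c4ccc(OCc5ccccc5)cc4)oc4cc(OCc5ccccc5)cc(OCc5ccccc5)c4c3=O)cc1)C[C@@H]2OC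
A5 | alternative 2 | 2-hydroxy-4,6-dimethoxybenzaldehyde | COc1cc(O)c(C=O)c(OC)c1
A6 | alternative 2 | 5,7-bis(benzyloxy)-2-[4-(benzyloxy)phenyl]-3-(4-ethenylphenoxy)-4H-chromen-4-one | C=Cc1ccc(Oc2c(-c3ccc(OCc4ccccc4)cc3)oc3cc(OCc4ccccc4)cc(OCc4ccccc4)c3c2=O)cc1
A7 | alternative 2 | trimethyl orthoformate | COC(OC)OC
A8 | alternative 3 | 5,7-bis(benzyloxy)-2-[4-(benzyloxy)phenyl]-3-(4-bromophenoxy)-4H-chromen-4-one | Brc1ccc(Oc2c(-c3ccc(OCc4ccccc4)cc3)oc3cc(OCc4ccccc4)cc(OCc4ccccc4)c3c2=O)cc1
A9 | alternative 3 | 4,6-bis(benzyloxy)-2-[4-(benzyloxy)phenyl]-3-[(trimethylsilyl)oxy]-1-benzofuran | C[Si](C)(C)Oc1c(-c2ccc(OCc3ccccc3)cc2)oc2cc(OCc3ccccc3)cc(OCc3ccccc3)c12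
A10 | alternative 3 | 3-(4-bromophenoxy)-3-chloro-3H-diazirine | ClC1(Oc2ccc(Br)cc2)N=N1
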